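## The problem

The target 25 is a B-type proanthocyanidin trimer: C4 of a top (−)-epicatechin 3-O-gallate is bonded to C6 of a middle (−)-epicatechin 3-O-gallate, whose C4 is bonded to C8 of a bottom (+)-catechin. It has eight stereocentres: C2, C3 and C4 of each upper unit (2R,3R; C2 aryl cis to the C3 ester; C4 aryl β and trans to the ester) and C2, C3 of the catechin (2R,3S). The catechin centres are too remote to control either upper ring, so each upper ring C needs its own source of absolute configuration; inside one ring C the three centres are contiguous and can control each other. The 4→6 bond is the regiochemical crux, because ring A of a flavan reacts with C4 electrophiles at C8 in preference to C6. Eighteen phenols (air oxidation), two hindered gallate esters (base, hard nucleophiles), the interflavan bonds (C4 re-ionises in strong acid) and the C2 centres (base-induced ring opening) forbid harsh conditions late in the route. Two structural features open a cycloaddition route. In each upper unit, O1–C2 and C3–C4 of ring C enclose all three stereocentres and C3 carries the ester, so cutting both bonds leaves an ortho-quinone methide (O1=C8a–C4a=C4) and a Z enol gallate. Ring A of the middle unit, before its ring C exists, is a 2,6-dioxygenated 4-hydroxyphenyl group with a local twofold axis through C6 and C8a, so its two positions ortho to the phenol are equivalent and functionalisation there can only give the 4→6 pattern.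

## Retrosynthesis

**25 to 24.** No skeletal bond is cut. All nineteen hydroxyl groups are carried as benzyl ethers in 24 and released by one hydrogenolysis. Benzyl is preferred to acetal, silyl or acyl protection because its removal is neutral; acid would re-ionise C4 and base would attack the gallates and C2. This fixes the rule that every fragment arrives benzylated.

**24 to 22 and 11.** O1–C2 and C3–C4 of the middle ring C are cut together, leading to ortho-quinone methide 23 (from benzhydrol 22 by loss of water) and the Z enol gallate 11. The neighbouring cut at the C4–C8 interflavan bond would need an intact middle unit already joined 4→6 to the top unit, the connection flavan chemistry makes least willingly. The precursor has one ring, three stereocentres and one ester fewer. The forward reaction must be regioselective (C3 to C4, O1 to C2), suprafacial on the Z alkene, endo, and face-selective under catalyst control beside existing stereocentres.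

**22 to 15 and 19.** The carbinol carbon of 22 is the future C4 of the middle unit. Cutting its bond to C8 of the bottom unit gives salicylaldehyde 15 and an aryl nucleophile (arylmagnesium bromide 21, made through aryllithium 20 from bromide 19). The carbinol configuration is irrelevant, so this is the cheapest point to attach the chiral-pool fragment. 19 goes back through ethers 18 and 17 to (+)-catechin 16, which supplies C2 and C3 of the bottom unit. The addition has to spare the gallate of 15, hence magnesium and not lithium as counter-ion.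

**15 to 14 to 13.** The formyl carbon is removed (ortho-formylation of phenol 14) and the phenol is masked as silyl ether 13. Because of the twofold axis of the C4 aryl group, either ortho position gives the same aldehyde, and no regiochemical decision is needed. Carrying the formyl group or the bottom unit through the first cycloaddition would put an electrophilic aldehyde or a second ionisable carbinol into that step.

**13 to 7 and 11 (key disconnection).** The same double cut in the top ring C gives ortho-quinone methide 12 (from benzhydrol 7) and again 11, so one dienophile serves both upper units. Cuts at C4–aryl (flavan cation plus arene) or at C2–aryl would leave ring C and its C2/C3 centres to be made separately, in practice from (−)-epicatechin. Here the precursors are a racemic carbinol and an achiral alkene, and the step must create C2, C3 and C4 with absolute control from a chiral phosphoric acid.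

**7 to 2 and 5.** The carbinol–aryl bond is cut into salicylaldehyde 2 and aryllithium 6, which comes from bromide 5 by halogen–metal exchange. 5 comes from silyl ether 4 and 3,5-bis(benzyloxy)phenol 3; 2 comes from 2,4,6-trihydroxybenzaldehyde 1 by twofold benzylation. The sequence asks for one regioselective bromination, para to the silyloxy group of 4.

**11 to 9 and 10.** The vinylic C–O bond is cut into alkyne 9 and 3,4,5-tris(benzyloxy)benzoic acid 10. Enolate acylation of an arylacetaldehyde, the obvious alternative, gives no reliable control of alkene geometry. 9 is the one-carbon homologue of 3,4-bis(benzyloxy)benzaldehyde 8. The addition must be anti-Markovnikov and Z-selective, which a ruthenium vinylidene pathway provides.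

## Roads not taken

**Alternative 1:** The cut is at both C2–aryl bonds of the upper units, so the two catechol B rings arrive last.
- Forward key step: a trimeric core with acetoxy groups at C2 of the top and middle units is ionised with BF3·OEt2 to two cyclic oxocarbenium ions, and an arylzinc nucleophile adds to both. The product is A1, the benzyl-protected trimer with silyl ethers on the two upper C3 oxygens.
- Merits: both B rings come from one simple nucleophile, C-arylation of six-membered oxocarbenium ions is an established reaction type, and B-ring analogues would be one step away.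
- Weak points: the substrate of that step must already hold both interflavan bonds, the 4→6 regiochemistry and C3/C4 of both upper units, so the hard part is moved, not shortened. The aryl group must enter cis to the C3 silyloxy group and trans to the C4 aryl group at two different cations in one flask, and nothing guarantees that the neighbouring alkoxy group and the pseudo-axial C4 aryl group cooperate in both rings. BF3 is the kind of reagent under which C4–aryl bonds and the new benzylic C2–O1 bonds re-ionise. After A1, two desilylations at hindered carbinols and two esterifications still precede hydrogenolysis.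
- Comparison: in precedent this road is stronger, since none of its reactions is a new type. Against that, the chosen plan makes C2, C3, C4 and the ester of an upper unit in one step from achiral fragments and solves the 4→6 problem by symmetry.

**Alternative 2:** The cut is C4–C4a of the middle unit.
- Forward key step: an aryl ether in which O1 of the middle ring A is tethered to a trans epoxide is treated with acid. The epoxide opens at the benzylic carbon bearing the catechin C8 aryl group, and an ortho carbon of the symmetric bis(benzyloxy)phenyl ether attacks with inversion (intramolecular Friedel–Crafts closure of a six-membered ring). The product is A2, the protected trimer with a free C3 hydroxyl on the middle unit.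
- Merits: the 3,4-trans relationship follows from a stereospecific inversion, the same ring symmetry removes the regiochemical question, the absolute configuration can come from a reliable asymmetric oxidation of an E alkene, and epoxide–arene cyclisation is a known reaction type.
- Weak points: the epoxide carbon carries a 2,4,6-trioxygenated aryl group and will ionise to a free cation, which erodes the inversion and invites 1,2-shift to a ketone. The substrate needs a configurationally defined benzylic aryl ether at C2 next to the epoxide, itself made by substitution at a carbon prone to ionisation. The attacking arene is flanked by the top unit. The middle gallate must afterwards be put on a carbinol wedged between two aryl-bearing carbons.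
- Comparison: this road is better in that C3/C4 rest on a stereospecific event and not on an endo preference, and it needs no new reaction type. The chosen plan sets against it convergence (each upper unit from a benzhydrol and one common enol ester) and delivery of the ester with the ring. The ease of ionisation at C4 that undermines A2 is what drives the cycloaddition.

**Alternative 3:** The cut runs through ring A of the middle unit (C6–C7, C7–C8 and C4a–C5).
- Forward key step: a top unit carrying a silyloxyalkyne at C4 is heated with a 3-alkoxycyclobutenone. Electrocyclic opening to a vinylketene, (2+2) addition to the alkyne, ring opening and 6π closure give the phenol A3. In A3 O7 is free, O5 is silylated, the future O1 is a methoxymethyl ether and C4a carries a silyloxymethyl group.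
- Merits: the substitution pattern of the pentasubstituted ring is fixed by mechanism, every oxygen is distinguished, and the future C4 carbon of the middle unit is already attached. The method would also serve unsymmetrical A rings.
- Weak points: the ring being built is phloroglucinol, which can be bought. Building it atom by atom puts a thermal vinylketene reaction on an intermediate with a gallate ester and a hindered secondary centre at C4. The alkyne-bearing top unit has no short access. Three different protecting groups must later be adjusted. After A3 the middle ring C and the bottom unit are still to come.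
- Comparison: this road is better in generality and in not depending on a regioselective bromination or on equivalent ortho positions. The chosen plan sets against it three simple steps (2 to 4) to the same aryl group and no high-temperature step on an advanced intermediate.

Key step: step 7

Assumption 1: the phosphoric acid antipode that delivers the (2R,3R) series is meant for steps 7 and 14; which antipode this is cannot be deduced from the structures.

Assumption 2: flavan numbering (O1, C2, C3, C4, C4a, C5 to C8, C8a) and α/β descriptors are used; the CIP letter at C4 of the top unit can change between intermediates through priority changes alone, while the arrangement (C4 aryl β, trans to the C3 oxygen) is the same from 13 to 25.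

Assumption 3: compounds 1, 3, 8, 10 and 16 are taken as commercial.

## Route

Step 1
Reactants: 1 2,4,6-trihydroxybenzaldehyde
Product: 2 2,4-bis(benzyloxy)-6-hydroxybenzaldehyde
Conditions: BnBr (2.05 equiv), K2CO3, DMF, 0 °C to rt
Reagents that add atoms: benzyl bromide, BrCc1ccccc1
Why: Williamson ether synthesis; the hydroxyl para to the formyl group is the most acidic and one ortho hydroxyl follows, while the second ortho hydroxyl stays hydrogen-bonded to the carbonyl group and is left free as the future O1 of the top unit.

Step 2
Reactants: 3 3,5-bis(benzyloxy)phenol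
Product: 4 [3,5-bis(benzyloxy)phenoxy]tri(propan-2-yl)silane
Conditions: TIPSCl, imidazole, DMF, rt
Reagents that add atoms: chlorotri(propan-2-yl)silane, CC(C)[Si](Cl)(C(C)C)C(C)C
Why: Standard silylation of a phenol; the bulky silyl ether marks the oxygen that becomes O1 of the middle unit and shields both carbons next to it.

Step 3
Reactants: 4 [3,5-bis(benzyloxy)phenoxy]tri(propan-2-yl)silane
Product: 5 [4-bromo-3,5-bis(benzyloxy)phenoxy]tri(propan-2-yl)silane
Conditions: NBS (1.0 equiv), CH2Cl2, −78 to 0 °C
Reagents that add atoms: N-bromosuccinimide, O=C1CCC(=O)N1Br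
Why: Electrophilic aromatic bromination of a phloroglucinol triether; the isopropyl groups block both carbons ortho to the silyloxy group, so bromine should enter para to it, between the two benzyloxy groups.

Step 4
Reactants: 5 [4-bromo-3,5-bis(benzyloxy)phenoxy]tri(propan-2-yl)silane; 2 2,4-bis(benzyloxy)-6-hydroxybenzaldehyde
Product: 7 racemic [2,4-bis(benzyloxy)-6-hydroxyphenyl][2,6-bis(benzyloxy)-4-(triisopropylsilyloxy)phenyl]methanol, via aryllithium 6 (not isolated)
Conditions: 5 (2.2 equiv), n-BuLi (2.2 equiv), THF, −78 °C; then 2, −78 to −20 °C; H2O; Et3N-deactivated silica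
Reagents that add atoms: none
Why: Bromine–lithium exchange outruns benzylic deprotonation at −78 °C; one equivalent of 6 deprotonates the phenol of 2 and the second adds to the formyl group (1,2-addition of an aryllithium). The carbinol centre is racemic and is destroyed in step 7.

Step 5
Reactants: 8 3,4-bis(benzyloxy)benzaldehyde
Product: 9 1,2-bis(benzyloxy)-4-ethynylbenzene
Conditions: dimethyl (1-diazo-2-oxopropyl)phosphonate, K2CO3, MeOH/THF, rt
Reagents that add atoms: dimethyl (1-diazo-2-oxopropyl)phosphonate, COP(=O)(OC)C(=[N+]=[N-])C(C)=O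
Why: Seyferth–Gilbert homologation in the Ohira–Bestmann form; the diazophosphonate anion adds to the aldehyde, and loss of phosphate and N2 followed by 1,2-hydride shift gives the terminal alkyne without touching benzyl ethers.

Step 6
Reactants: 9 1,2-bis(benzyloxy)-4-ethynylbenzene; 10 3,4,5-tris(benzyloxy)benzoic acid
Product: 11 (Z)-2-[3,4-bis(benzyloxy)phenyl]ethenyl 3,4,5-tris(benzyloxy)benzoate
Conditions: Ru(methallyl)2(dppb) (2 mol %), toluene, 50 °C
Reagents that add atoms: none
Why: Ruthenium-catalysed anti-Markovnikov hydro-oxycarbonylation of a terminal alkyne; the carboxylate adds to the α-carbon of a ruthenium vinylidene and protonolysis gives the Z enol ester, as established for arylacetylenes and benzoic acids with this catalyst.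

Step 7
Reactants: 7 racemic [2,4-bis(benzyloxy)-6-hydroxyphenyl][2,6-bis(benzyloxy)-4-(triisopropylsilyloxy)phenyl]methanol; 11 (Z)-2-[3,4-bis(benzyloxy)phenyl]ethenyl 3,4,5-tris(benzyloxy)benzoate
Product: 13 (2R,3R,4S)-5,7-bis(benzyloxy)-2-[3,4-bis(benzyloxy)phenyl]-4-[2,6-bis(benzyloxy)-4-(triisopropylsilyloxy)phenyl]chroman-3-yl 3,4,5-tris(benzyloxy)benzoate (2,3-cis, 3,4-trans), via ortho-quinone methide 12 (not isolated)
Conditions: TRIP [3,3'-bis(2,4,6-triisopropylphenyl)-1,1'-binaphthyl-2,2'-diyl hydrogen phosphate] (10 mol %, used as whichever enantiomer delivers 13), 4 Å MS, CH2Cl2, −30 to 0 °C; 11 (1.5 equiv), slow addition of 7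
Reagents that add atoms: none
Why: Proposed new method: the phosphoric acid protonates the carbinol of 7, water leaves, and the donor-stabilised cation collapses to ortho-quinone methide 12, which stays hydrogen-bonded to the chiral phosphate through its carbonyl oxygen; the closest known reaction type is the chiral phosphoric acid-catalysed (4+2) cycloaddition of ortho-quinone methides generated in situ with styrenes and enol ethers. Alkene 11 is polarised by its 3,4-dialkoxyphenyl group and not by the weakly donating acyloxy group, so its oxygen-bearing carbon is the nucleophilic end and bonds to the methide carbon (C3–C4), while charge builds at the benzylic carbon, which the methide oxygen captures (O1–C2). Ring C is therefore closed by an intermolecular, asynchronous, inverse-demand hetero-Diels–Alder addition of the oxadiene O1=C8a–C4a=C4 to the C2=C3 alkene. C2 and C3 come out cis because the addition is suprafacial on the Z alkene. C3 and C4 come out trans because the peri C5 benzyloxy group pushes the C4 aryl group of 12 to the carbonyl side (Z methide), and the endo transition state, with catechol ring and gallate under the diene, then places both dienophile substituents opposite that aryl group. The absolute sense is set by the phosphate, whose 3,3' aryl groups close one face of the bound methide. The step needs regioselectivity (from the styrene-type polarisation of 11) and retention of alkene geometry (from fast collapse of the tight ion pair at low temperature). It also needs suppression of Friedel–Crafts self-condensation of 12 (from the silyl group flanking both free carbons of the C4 aryl group, excess 11 and slow addition of 7).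

Step 8
Reactants: 13 silyl ether from step 7
Product: 14 (2R,3R,4S)-5,7-bis(benzyloxy)-2-[3,4-bis(benzyloxy)phenyl]-4-[2,6-bis(benzyloxy)-4-hydroxyphenyl]chroman-3-yl 3,4,5-tris(benzyloxy)benzoate
Conditions: TBAF (1.1 equiv), AcOH (1.2 equiv), THF, 0 °C
Reagents that add atoms: none
Why: Fluoride cleavage of an aryl silyl ether; acetic acid buffers the phenoxide so that the gallate ester and C2 are not exposed to base.

Step 9
Reactants: 14 phenol from step 8
Product: 15 (2R,3R)-5,7-bis(benzyloxy)-2-[3,4-bis(benzyloxy)phenyl]-4β-[2,6-bis(benzyloxy)-3-formyl-4-hydroxyphenyl]chroman-3-yl 3,4,5-tris(benzyloxy)benzoate (C4 aryl trans to the ester)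
Conditions: MgCl2, Et3N, (CH2O)n, THF, 65 °C; dilute HCl work-up
Reagents that add atoms: formaldehyde (as paraformaldehyde), C=O
Why: Magnesium phenoxide-directed ortho-formylation (Casnati–Skattebøl); formaldehyde is delivered inside the magnesium chelate to a carbon ortho to the phenol and the benzylic alkoxide is oxidised by a second formaldehyde. The two ortho carbons are equivalent through the twofold axis of the ring, so only one aldehyde can form, and its carbon becomes C4 of the middle unit.

Step 10
Reactants: 16 (+)-catechin
Product: 17 5,7,3',4'-tetra-O-benzyl-(+)-catechin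
Conditions: BnBr (4.2 equiv), K2CO3, DMF, 0 °C to rt
Reagents that add atoms: benzyl bromide, BrCc1ccccc1
Why: Williamson benzylation of the four phenols; carbonate is too weak a base to alkylate the secondary alcohol, and C2 and C3 are taken from the chiral pool unchanged.

Step 11
Reactants: 17 5,7,3',4'-tetra-O-benzyl-(+)-catechin
Product: 18 3,5,7,3',4'-penta-O-benzyl-(+)-catechin
Conditions: NaH, BnBr, Bu4NI (cat.), DMF, 0 °C to rt
Reagents that add atoms: benzyl bromide, BrCc1ccccc1
Why: Williamson ether synthesis at the secondary alcohol through its sodium alkoxide; no stereocentre is touched.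

Step 12
Reactants: 18 3,5,7,3',4'-penta-O-benzyl-(+)-catechin
Product: 19 8-bromo-3,5,7,3',4'-penta-O-benzyl-(+)-catechin
Conditions: NBS (1.0 equiv), CH2Cl2, −78 °C to rt
Reagents that add atoms: N-bromosuccinimide, O=C1CCC(=O)N1Br
Why: Electrophilic bromination; in benzylated flavans C8 is more accessible than C6, which lies between two benzyloxy groups, and this C8 selectivity is well established for catechin ethers.

Step 13
Reactants: 19 8-bromo-3,5,7,3',4'-penta-O-benzyl-(+)-catechin; 15 salicylaldehyde from step 9
Product: 22 benzhydrol in which the formyl carbon of 15 has become CH(OH) bonded to C8 of penta-O-benzyl-(+)-catechin (both carbinol epimers), via aryllithium 20 (not isolated), via arylmagnesium bromide 21 (not isolated)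
Conditions: 19 (2.2 equiv), n-BuLi, THF, −78 °C; MgBr2·OEt2, −78 to −40 °C; then 15, −40 to 0 °C; pH 7 buffer
Reagents that add atoms: none
Why: Bromine–lithium exchange and transmetalation give an arylmagnesium bromide, which is far less reactive toward the hindered, electron-rich benzoate than toward the aldehyde; the first equivalent forms the magnesium phenoxide, whose chelate activates the formyl group for 1,2-addition of the second. The carbinol epimers are used together because this centre is destroyed in step 14.

Step 14
Reactants: 22 benzhydrol from step 13; 11 (Z)-2-[3,4-bis(benzyloxy)phenyl]ethenyl 3,4,5-tris(benzyloxy)benzoate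
Product: 24 nonadeca-O-benzyl ether of the target (all eighteen phenols and the catechin C3 hydroxyl benzylated), via ortho-quinone methide 23 (not isolated)
Conditions: TRIP (10 to 20 mol %, using the enantiomer that gives 24), 4 Å MS, CH2Cl2, −30 to 0 °C; 11 (2 equiv), slow addition of 22
Reagents that add atoms: none
Why: Proposed new method: the same acid-catalysed dehydration and (4+2) addition as in step 7 (closest known type: phosphoric acid-catalysed cycloadditions of ortho-quinone methides with styrenes and enol ethers); 22 ionises through its middle-ring phenol to methide 23, the peri C5 benzyloxy group again holds the catechin C8 aryl group on the carbonyl side, and endo, suprafacial addition of 11 closes the middle ring C with 2,3-cis and 3,4-trans relationships. The same catalyst antipode is relied on to override the remote resident stereocentres.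

Step 15
Reactants: 24 nonadeca-O-benzyl ether from step 14
Product: 25 target
Conditions: H2 (1 atm), Pd(OH)2/C, THF/MeOH/H2O, rt; handled under argon
Reagents that add atoms: none
Why: Hydrogenolysis of all nineteen benzyl ethers under neutral conditions; the C4–aryl bonds, the C2–O1 bonds and the gallate esters are known to survive such conditions in benzylated proanthocyanidins.

## Compound list

1 | 2,4,6-trihydroxybenzaldehyde | O=Cc1c(O)cc(O)cc1O | starting material
2 | 2,4-bis(benzyloxy)-6-hydroxybenzaldehyde | O=Cc1c(O)cc(OCc9ccccc9)cc1OCc9ccccc9 | intermediate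
3 | 3,5-bis(benzyloxy)phenol | Oc1cc(OCc9ccccc9)cc(OCc9ccccc9)c1 | starting material
4 | [3,5-bis(benzyloxy)phenoxy]tri(propan-2-yl)silane | CC(C)[Si](Oc1cc(OCc9ccccc9)cc(OCc9ccccc9)c1)(C(C)C)C(C)C | intermediate
5 | [4-bromo-3,5-bis(benzyloxy)phenoxy]tri(propan-2-yl)silane | CC(C)[Si](Oc1cc(OCc9ccccc9)c(Br)c(OCc9ccccc9)c1)(C(C)C)C(C)C | intermediate
6 | [2,6-bis(benzyloxy)-4-(triisopropylsilyloxy)phenyl]lithium | [Li]c1c(OCc9ccccc9)cc(O[Si](C(C)C)(C(C)C)C(C)C)cc1OCc9ccccc9 | intermediate
7 | racemic [2,4-bis(benzyloxy)-6-hydroxyphenyl][2,6-bis(benzyloxy)-4-(triisopropylsilyloxy)phenyl]methanol | OC(c1c(O)cc(OCc9ccccc9)cc1OCc9ccccc9)c1c(OCc9ccccc9)cc(O[Si](C(C)C)(C(C)C)C(C)C)cc1OCc9ccccc9 | intermediate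
8 | 3,4-bis(benzyloxy)benzaldehyde | O=Cc1ccc(OCc9ccccc9)c(OCc9ccccc9)c1 | starting material
9 | 1,2-bis(benzyloxy)-4-ethynylbenzene | C#Cc1ccc(OCc9ccccc9)c(OCc9ccccc9)c1 | intermediate
10 | 3,4,5-tris(benzyloxy)benzoic acid | OC(=O)c1cc(OCc9ccccc9)c(OCc9ccccc9)c(OCc9ccccc9)c1 | starting material
11 | (Z)-2-[3,4-bis(benzyloxy)phenyl]ethenyl 3,4,5-tris(benzyloxy)benzoate | O=C(O/C=C\c1ccc(OCc9ccccc9)c(OCc9ccccc9)c1)c1cc(OCc9ccccc9)c(OCc9ccccc9)c(OCc9ccccc9)c1 | intermediate
12 | (6Z)-3,5-bis(benzyloxy)-6-{[2,6-bis(benzyloxy)-4-(triisopropylsilyloxy)phenyl]methylidene}cyclohexa-2,4-dien-1-one (aryl group on the carbonyl side) | O=C1C=C(OCc9ccccc9)C=C(OCc9ccccc9)/C1=C/c1c(OCc9ccccc9)cc(O[Si](C(C)C)(C(C)C)C(C)C)cc1OCc9ccccc9 | intermediate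
13 | (2R,3R,4S)-5,7-bis(benzyloxy)-2-[3,4-bis(benzyloxy)phenyl]-4-[2,6-bis(benzyloxy)-4-(triisopropylsilyloxy)phenyl]chroman-3-yl 3,4,5-tris(benzyloxy)benzoate (2,3-cis, 3,4-trans) | O=C(O[C@@H]1[C@@H](c2c(OCc9ccccc9)cc(O[Si](C(C)C)(C(C)C)C(C)C)cc2OCc9ccccc9)c2c(OCc9ccccc9)cc(OCc9ccccc9)cc2O[C@@H]1c1ccc(OCc9ccccc9)c(OCc9ccccc9)c1)c1cc(OCc9ccccc9)c(OCc9ccccc9)c(OCc9ccccc9)c1 | intermediate
14 | (2R,3R,4S)-5,7-bis(benzyloxy)-2-[3,4-bis(benzyloxy)phenyl]-4-[2,6-bis(benzyloxy)-4-hydroxyphenyl]chroman-3-yl 3,4,5-tris(benzyloxy)benzoate | O=C(O[C@@H]1[C@@H](c2c(OCc9ccccc9)cc(O)cc2OCc9ccccc9)c2c(OCc9ccccc9)cc(OCc9ccccc9)cc2O[C@@H]1c1ccc(OCc9ccccc9)c(OCc9ccccc9)c1)c1cc(OCc9ccccc9)c(OCc9ccccc9)c(OCc9ccccc9)c1 | intermediate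
15 | (2R,3R)-5,7-bis(benzyloxy)-2-[3,4-bis(benzyloxy)phenyl]-4β-[2,6-bis(benzyloxy)-3-formyl-4-hydroxyphenyl]chroman-3-yl 3,4,5-tris(benzyloxy)benzoate (2,3-cis, 3,4-trans) | O=C(O[C@@H]1[C@@H](c2c(OCc9ccccc9)c(C=O)c(O)cc2OCc9ccccc9)c2c(OCc9ccccc9)cc(OCc9ccccc9)cc2O[C@@H]1c1ccc(OCc9ccccc9)c(OCc9ccccc9)c1)c1cc(OCc9ccccc9)c(OCc9ccccc9)c(OCc9ccccc9)c1 | intermediate
16 | (+)-catechin, (2R,3S) | O[C@H]1Cc2c(O)cc(O)cc2O[C@@H]1c1ccc(O)c(O)c1 | starting material
17 | 5,7,3',4'-tetra-O-benzyl-(+)-catechin | O[C@H]1Cc2c(OCc9ccccc9)cc(OCc9ccccc9)cc2O[C@@H]1c1ccc(OCc9ccccc9)c(OCc9ccccc9)c1 | intermediate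
18 | 3,5,7,3',4'-penta-O-benzyl-(+)-catechin | c9ccccc9CO[C@H]1Cc2c(OCc9ccccc9)cc(OCc9ccccc9)cc2O[C@@H]1c1ccc(OCc9ccccc9)c(OCc9ccccc9)c1 | intermediate
19 | 8-bromo-3,5,7,3',4'-penta-O-benzyl-(+)-catechin | c9ccccc9CO[C@H]1Cc2c(OCc9ccccc9)cc(OCc9ccccc9)c(Br)c2O[C@@H]1c1ccc(OCc9ccccc9)c(OCc9ccccc9)c1 | intermediate
20 | 8-lithio-3,5,7,3',4'-penta-O-benzyl-(+)-catechin | c9ccccc9CO[C@H]1Cc2c(OCc9ccccc9)cc(OCc9ccccc9)c([Li])c2O[C@@H]1c1ccc(OCc9ccccc9)c(OCc9ccccc9)c1 | intermediate
21 | 8-(bromomagnesio)-3,5,7,3',4'-penta-O-benzyl-(+)-catechin | c9ccccc9CO[C@H]1Cc2c(OCc9ccccc9)cc(OCc9ccccc9)c([Mg]Br)c2O[C@@H]1c1ccc(OCc9ccccc9)c(OCc9ccccc9)c1 | intermediate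
22 | benzhydrol: compound 15 with CH(OH)–(C8 of penta-O-benzyl-(+)-catechin) in place of the formyl group, both carbinol epimers | O=C(O[C@@H]1[C@@H](c2c(OCc9ccccc9)c(C(O)c3c(OCc9ccccc9)cc(OCc9ccccc9)c4c3O[C@H](c3ccc(OCc9ccccc9)c(OCc9ccccc9)c3)[C@@H](OCc9ccccc9)C4)c(O)cc2OCc9ccccc9)c2c(OCc9ccccc9)cc(OCc9ccccc9)cc2O[C@@H]1c1ccc(OCc9ccccc9)c(OCc9ccccc9)c1)c1cc(OCc9ccccc9)c(OCc9ccccc9)c(OCc9ccccc9)c1 | intermediate
23 | ortho-quinone methide from 22: middle ring as 3,5-bis(benzyloxy)cyclohexa-2,4-dien-1-one carrying the top unit at ring carbon 4 and an exocyclic C=CH–(catechin C8) at ring carbon 6, catechin aryl group on the carbonyl side (Z) | O=C(O[C@@H]1[C@@H](C2=C(OCc9ccccc9)/C(=C/c3c(OCc9ccccc9)cc(OCc9ccccc9)c4c3O[C@H](c3ccc(OCc9ccccc9)c(OCc9ccccc9)c3)[C@@H](OCc9ccccc9)C4)C(=O)C=C2OCc9ccccc9)c2c(OCc9ccccc9)cc(OCc9ccccc9)cc2O[C@@H]1c1ccc(OCc9ccccc9)c(OCc9ccccc9)c1)c1cc(OCc9ccccc9)c(OCc9ccccc9)c(OCc9ccccc9)c1 | intermediate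
24 | nonadeca-O-benzyl ether of 25 (top and middle units 2,3-cis-3,4-trans with 4β aryl; bottom unit 2R,3S) | O=C(O[C@@H]1[C@@H](c2c(OCc9ccccc9)cc3c(c2OCc9ccccc9)[C@H](c2c(OCc9ccccc9)cc(OCc9ccccc9)c4c2O[C@H](c2ccc(OCc9ccccc9)c(OCc9ccccc9)c2)[C@@H](OCc9ccccc9)C4)[C@@H](OC(=O)c2cc(OCc9ccccc9)c(OCc9ccccc9)c(OCc9ccccc9)c2)[C@@H](c2ccc(OCc9ccccc9)c(OCc9ccccc9)c2)O3)c2c(OCc9ccccc9)cc(OCc9ccccc9)cc2O[C@@H]1c1ccc(OCc9ccccc9)c(OCc9ccccc9)c1)c1cc(OCc9ccccc9)c(OCc9ccccc9)c(OCc9ccccc9)c1 | intermediate
25 | target; top unit 2R,3R,4S, middle unit 2R,3R,4R, bottom unit 2R,3S | O=C(O[C@@H]1[C@@H](c2c(O)cc3c(c2O)[C@H](c2c(O)cc(O)c4c2O[C@H](c2ccc(O)c(O)c2)[C@@H](O)C4)[C@@H](OC(=O)c2cc(O)c(O)c(O)c2)[C@@H](c2ccc(O)c(O)c2)O3)c2c(O)cc(O)cc2O[C@@H]1c1ccc(O)c(O)c1)c1cc(O)c(O)c(O)c1 | target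

## Step count and risks

Total: 15 steps. Longest linear sequence: 9 steps (3 to 25 through steps 2, 3, 4, 7, 8, 9, 13, 14, 15).

**Step 7 (key step, Proposed new method).**
- What may go wrong: no addition or reversed regiochemistry if the acyloxy group damps the alkene or the highly stabilised cation is too weak an electrophile. Stepwise addition with bond rotation in the benzylic cation before ring closure would erode the 2,3-cis relationship. Exo addition or an E methide would give the 3,4-cis isomer. A loose ion pair would give poor facial selectivity. Friedel–Crafts self-condensation of 12 through the free C8 of its phenol ring and acyl transfer from the enol ester to the phenol are competing processes.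
- Fallback (known chemistry), setting out from 4 and 10 and returning at 13: ring C of the top unit is taken from the chiral pool and only the C4–aryl bond is made. (−)-Epicatechin is benzylated (BnBr, K2CO3) to 5,7,3',4'-tetra-O-benzyl-(−)-epicatechin F1. DDQ and 2-ethoxyethanol oxidise F1 at C4 to the acetal 4β-(2-ethoxyethoxy)-5,7,3',4'-tetra-O-benzyl-(−)-epicatechin F2. TMSOTf in CH2Cl2 at −78 °C ionises F2 in the presence of excess arene 4, which should capture the C4 cation para to its silyloxy group and trans to the C3 oxygen, giving the 4β-aryl flavan-3-ol F3. Steglich esterification of F3 with acid 10 (DCC, DMAP) gives 13.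

**Step 14 (Proposed new method).**
- What may go wrong: mismatch between the catalyst and the resident stereocentres (the catechin C2 aryl group lies close to the methide oxygen), greater congestion at the methide carbon than in step 7, and oligomerisation through the free C8 of the middle ring.
- Fallback (known chemistry), setting out from 18 and 10 and returning at 25: the middle unit is also taken from (−)-epicatechin and joined by Lewis acid flavan couplings with orthogonal C4 leaving groups. F1 (see step 7) is brominated with NBS to 8-bromo-5,7,3',4'-tetra-O-benzyl-(−)-epicatechin F4. F4 is oxidised with DDQ and 2-ethoxyethanol to 8-bromo-4β-(2-ethoxyethoxy)-5,7,3',4'-tetra-O-benzyl-(−)-epicatechin F5. F5 is exchanged with 2,6-dimethylbenzenethiol and BF3·OEt2 to 8-bromo-4β-(2,6-dimethylphenylsulfanyl)-5,7,3',4'-tetra-O-benzyl-(−)-epicatechin F6, a nucleophile with only C6 free and a C4–S bond inert to hard Lewis acids. TMSOTf-promoted coupling of F2 (see step 7) with F6 should give the 4β→6 dimer F7. Activation of the thioether of F7 with a thiophilic silver salt (AgOTf) in the presence of 18 should form the 4β→8 bond and give the trimer F8. Double esterification of F8 with 10 (DCC, DMAP) gives the bis-gallate F9. Hydrogenolysis of F9 over Pd(OH)2/C with Et3N removes the benzyl groups and the bromine and gives 25.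

**Step 3.**
- What may go wrong: bromination ortho to the silyloxy group or double bromination, because all three ring carbons are activated and the selectivity rests on steric shielding alone.
- Fallback, setting out from 3 and returning at 7 (compounds 2, 5 and 6 are then not needed): the polarity of the benzhydrol assembly is reversed. Vilsmeier–Haack formylation of 3 (POCl3, DMF) should give mainly the para-formyl phenol 2,6-bis(benzyloxy)-4-hydroxybenzaldehyde F10, separable from its hydrogen-bonded ortho isomer. Silylation of F10 (TIPSCl, imidazole) gives 2,6-bis(benzyloxy)-4-(triisopropylsilyloxy)benzaldehyde F11. A second portion of 3, deprotonated with EtMgBr in toluene, is then hydroxyalkylated at its ortho carbon by F11 (ortho-specific hydroxyalkylation of a magnesium phenoxide) to give 7.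

**Step 13.**
- What may go wrong: attack of the arylmetal on the gallate ester, or failure of the hindered arylmagnesium species to add to the di-ortho-substituted, phenoxide-deactivated aldehyde, leaving only protonation to 18.
- Fallback, setting out from 14 and 19 and returning at 22 (step 9 is then not needed): the bond polarity is reversed. Bromide 19 is lithiated (n-BuLi, −78 °C) and quenched with DMF to give 8-formyl-3,5,7,3',4'-penta-O-benzyl-(+)-catechin F12. Phenol 14, deprotonated with EtMgBr in toluene, is then hydroxyalkylated by F12 at either of its two equivalent ortho carbons to give 22.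

## Further compounds

F1 | step 7 | 5,7,3',4'-tetra-O-benzyl-(−)-epicatechin | O[C@@H]1Cc2c(OCc9ccccc9)cc(OCc9ccccc9)cc2O[C@@H]1c1ccc(OCc9ccccc9)c(OCc9ccccc9)c1
F2 | step 7 | 4β-(2-ethoxyethoxy)-5,7,3',4'-tetra-O-benzyl-(−)-epicatechin (3,4-trans) | O[C@@H]1[C@@H](OCCOCC)c2c(OCc9ccccc9)cc(OCc9ccccc9)cc2O[C@@H]1c1ccc(OCc9ccccc9)c(OCc9ccccc9)c1
F3 | step 7 | 4β-[2,6-bis(benzyloxy)-4-(triisopropylsilyloxy)phenyl]-5,7,3',4'-tetra-O-benzyl-(−)-epicatechin (free C3 hydroxyl, 3,4-trans) | O[C@@H]1[C@@H](c2c(OCc9ccccc9)cc(O[Si](C(C)C)(C(C)C)C(C)C)cc2OCc9ccccc9)c2c(OCc9ccccc9)cc(OCc9ccccc9)cc2O[C@@H]1c1ccc(OCc9ccccc9)c(OCc9ccccc9)c1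
F4 | step 14 | 8-bromo-5,7,3',4'-tetra-O-benzyl-(−)-epicatechin | O[C@@H]1Cc2c(OCc9ccccc9)cc(OCc9ccccc9)c(Br)c2O[C@@H]1c1ccc(OCc9ccccc9)c(OCc9ccccc9)c1
F5 | step 14 | 8-bromo-4β-(2-ethoxyethoxy)-5,7,3',4'-tetra-O-benzyl-(−)-epicatechin | O[C@@H]1[C@@H](OCCOCC)c2c(OCc9ccccc9)cc(OCc9ccccc9)c(Br)c2O[C@@H]1c1ccc(OCc9ccccc9)c(OCc9ccccc9)c1
F6 | step 14 | 8-bromo-4β-(2,6-dimethylphenylsulfanyl)-5,7,3',4'-tetra-O-benzyl-(−)-epicatechin | O[C@@H]1[C@@H](Sc2c(C)cccc2C)c2c(OCc9ccccc9)cc(OCc9ccccc9)c(Br)c2O[C@@H]1c1ccc(OCc9ccccc9)c(OCc9ccccc9)c1
F7 | step 14 | tetra-O-benzyl-epicatechin-(4β→6)-[8-bromo-4β-(2,6-dimethylphenylsulfanyl)-tetra-O-benzyl-epicatechin], both C3 hydroxyls free | O[C@@H]1[C@@H](c2c(OCc9ccccc9)c(Br)c3c(c2OCc9ccccc9)[C@H](Sc2c(C)cccc2C)[C@@H](O)[C@@H](c2ccc(OCc9ccccc9)c(OCc9ccccc9)c2)O3)c2c(OCc9ccccc9)cc(OCc9ccccc9)cc2O[C@@H]1c1ccc(OCc9ccccc9)c(OCc9ccccc9)c1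
F8 | step 14 | benzyl-protected trimer (4β→6, 4β→8) with bromine at C8 of the middle unit, C3 hydroxyls of the two upper units free | O[C@@H]1[C@@H](c2c(OCc9ccccc9)c(Br)c3c(c2OCc9ccccc9)[C@H](c2c(OCc9ccccc9)cc(OCc9ccccc9)c4c2O[C@H](c2ccc(OCc9ccccc9)c(OCc9ccccc9)c2)[C@@H](OCc9ccccc9)C4)[C@@H](O)[C@@H](c2ccc(OCc9ccccc9)c(OCc9ccccc9)c2)O3)c2c(OCc9ccccc9)cc(OCc9ccccc9)cc2O[C@@H]1c1ccc(OCc9ccccc9)c(OCc9ccccc9)c1
F9 | step 14 | compound 24 carrying bromine at C8 of the middle unit (bis[3,4,5-tris(benzyloxy)benzoate] of F8) | O=C(O[C@@H]1[C@@H](c2c(OCc9ccccc9)c(Br)c3c(c2OCc9ccccc9)[C@H](c2c(OCc9ccccc9)cc(OCc9ccccc9)c4c2O[C@H](c2ccc(OCc9ccccc9)c(OCc9ccccc9)c2)[C@@H](OCc9ccccc9)C4)[C@@H](OC(=O)c2cc(OCc9ccccc9)c(OCc9ccccc9)c(OCc9ccccc9)c2)[C@@H](c2ccc(OCc9ccccc9)c(OCc9ccccc9)c2)O3)c2c(OCc9ccccc9)cc(OCc9ccccc9)cc2O[C@@H]1c1ccc(OCc9ccccc9)c(OCc9ccccc9)c1)c1cc(OCc9ccccc9)c(OCc9ccccc9)c(OCc9ccccc9)c1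
F10 | step 3 | 2,6-bis(benzyloxy)-4-hydroxybenzaldehyde | O=Cc1c(OCc9ccccc9)cc(O)cc1OCc9ccccc9
F11 | step 3 | 2,6-bis(benzyloxy)-4-(triisopropylsilyloxy)benzaldehyde | O=Cc1c(OCc9ccccc9)cc(O[Si](C(C)C)(C(C)C)C(C)C)cc1OCc9ccccc9
F12 | step 13 | 8-formyl-3,5,7,3',4'-penta-O-benzyl-(+)-catechin | c9ccccc9CO[C@H]1Cc2c(OCc9ccccc9)cc(OCc9ccccc9)c(C=O)c2O[C@@H]1c1ccc(OCc9ccccc9)c(OCc9ccccc9)c1
A1 | alternative 1 | trideca-O-benzyl trimer with tert-butyldimethylsilyl ethers at the C3 oxygens of the top and middle units | CC(C)(C)[Si](C)(C)O[C@@H]1[C@@H](c2c(OCc9ccccc9)cc3c(c2OCc9ccccc9)[C@H](c2c(OCc9ccccc9)cc(OCc9ccccc9)c4c2O[C@H](c2ccc(OCc9ccccc9)c(OCc9ccccc9)c2)[C@@H](OCc9ccccc9)C4)[C@@H](O[Si](C)(C)C(C)(C)C)[C@@H](c2ccc(OCc9ccccc9)c(OCc9ccccc9)c2)O3)c2c(OCc9ccccc9)cc(OCc9ccccc9)cc2O[C@@H]1c1ccc(OCc9ccccc9)c(OCc9ccccc9)c1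
A2 | alternative 2 | hexadeca-O-benzyl trimer with the top gallate in place and a free C3 hydroxyl on the middle unit | O=C(O[C@@H]1[C@@H](c2c(OCc9ccccc9)cc3c(c2OCc9ccccc9)[C@H](c2c(OCc9ccccc9)cc(OCc9ccccc9)c4c2O[C@H](c2ccc(OCc9ccccc9)c(OCc9ccccc9)c2)[C@@H](OCc9ccccc9)C4)[C@@H](O)[C@@H](c2ccc(OCc9ccccc9)c(OCc9ccccc9)c2)O3)c2c(OCc9ccccc9)cc(OCc9ccccc9)cc2O[C@@H]1c1ccc(OCc9ccccc9)c(OCc9ccccc9)c1)c1cc(OCc9ccccc9)c(OCc9ccccc9)c(OCc9ccccc9)c1
A3 | alternative 3 | protected top gallate unit carrying at C4 a 6-hydroxy-4-(methoxymethoxy)-3-(tert-butyldimethylsilyloxymethyl)-2-(triisopropylsilyloxy)phenyl group | O=C(O[C@@H]1[C@@H](c2c(O)cc(OCOC)c(CO[Si](C)(C)C(C)(C)C)c2O[Si](C(C)C)(C(C)C)C(C)C)c2c(OCc9ccccc9)cc(OCc9ccccc9)cc2O[C@@H]1c1ccc(OCc9ccccc9)c(OCc9ccccc9)c1)c1cc(OCc9ccccc9)c(OCc9ccccc9)c(OCc9ccccc9)c1
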